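Saturday's run is the flask to read west against: same starting complex, 2 equiv of incoming ligand instead of 2.50 equiv.

| setting | Friday's | Saturday's | west | north-west |
|---|---|---|---|---|
| starting complex | 0.20 mM | 0.20 mM | 0.20 mM | 0.20 mM |
| incoming ligand | 0.55 equiv | 2 equiv | 2.50 equiv | 0.800 equiv |
| remark | run made earlier | run made earlier |  |  |
| time |  |  | 10 min | 10 min |

- Friday's (time / min: complex with two exchanged / %, complex with three exchanged / %): 1.33: 1.2, 0.1; 3.00: 1.0, 0; 4.00: 0.9, 0; 6.00: 0.9, 0; 8.00: 1.2, 0
- Saturday's (time / min: complex with two exchanged / %, complex with three exchanged / %): 1.33: 9.4, 1.6; 3.00: 10.1, 1.3; 4.00: 9.7, 1.3; 6.00: 9.7, 1.6; 8.00: 9.6, 1.5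

(scatter of a reading: 0.3 percentage points)

- for complex with three exchanged the idle adduct is counted in
- steps that have been proposed: starting complex + incoming ligand -> leaving ligand + complex with one exchanged; complex with one exchanged + incoming ligand -> leaving ligand + complex with two exchanged; complex with two exchanged + incoming ligand -> leaving ligand + complex with three exchanged; incoming ligand -> decomposed reagent; complex with three exchanged + incoming ligand <-> idle adduct; incoming ligand <-> dormant form

1. which of these holds the largest part of the starting complex at the end of west (starting complex / complex with two exchanged / complex with three exchanged / complex with one exchanged)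
2. which of these holds the largest part of the starting complex at the end of north-west (starting complex / complex with two exchanged / complex with three exchanged / complex with one exchanged)
3. final complex with two exchanged in west, as a percentage of the starting complex charged

1. Saturday's complex with two exchanged reads 9.4% at 1.33 min and 9.6% at 8.00 min, flat within the scatter of 0.3 percentage points. We therefore treat each reading as the end of its run, set by the dose.

2. Follow one site of the complex, assuming 3 like sites. Each ligand molecule meets a fork: it exchanges or it decomposes. Let p be the chance that a given site has exchanged by the end; the two-exchanged fraction is then 3·p·p·(1−p).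

3. Saturday's mean of 9.70% gives p = 0.201. So the capture share, the exchanges made per equivalent charged, is 3p divided by the dose: 0.301. We carry it at 0.20 mM of starting complex, the charge of Saturday's run and of west. Friday's mean of 1.04%, smaller than Saturday's under the same scatter, gives 0.331.

4. One-exchanged over starting complex is 3p/(1−p), so the two draw level where p is a quarter. That puts the crossing at 2.49 equiv by Saturday's share and 2.27 equiv by Friday's.

5. Saturday's flask has a ratio of 0.755, so starting complex leads there. West has p = 0.251 and a ratio of 1.01. Our reckoning for west is starting complex 42.0%, one-exchanged 42.2% and two-exchanged 14.2%. West's dose stands at or above both crossings, so we name one-exchanged, narrowly. North-west, at p = 0.0803, lies below both crossings, so we name starting complex there.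

6. The forecast differs on west. It names starting complex for west and starting complex for north-west, with 13.3% two-exchanged in west, on the ground that “the extent is about 0.6”.

    starting complex + incoming ligand → leaving ligand + complex with one exchanged (k = 531 M⁻¹ s⁻¹)
    complex with one exchanged + incoming ligand → leaving ligand + complex with two exchanged (k = 312 M⁻¹ s⁻¹)
    complex with two exchanged + incoming ligand → leaving ligand + complex with three exchanged (k = 218 M⁻¹ s⁻¹)
    incoming ligand → decomposed reagent (k = 0.198 s⁻¹)
    complex with three exchanged + incoming ligand ⇌ idle adduct, settled at all times (K = 53400 M⁻¹)
    incoming ligand ⇌ dormant form (K = 0.117, k = 0.287 s⁻¹)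

West ends with complex with one exchanged largest at 44.6%, against 39.7% starting complex and 13.6% two-exchanged, while north-west ends with starting complex at 75.2%. West's incoming ligand, the limiting reagent, is down to 0% of its charge, and the leaving ligand of 0.156 mM is 31.2% of the ligand charged. Now a neighbour of west charged with 1.00 equiv and the same starting complex: the capture share of 0.301 gives p = 0.100, hence starting complex 72.9% and two-exchanged 2.70%. That neighbour ends with starting complex 69.9% and two-exchanged 2.96%.

The data are calculated for substances that don't exist; the scatter is artificial.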